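Everything rests on cutting ring B at C8–C9. In ring A the quaternary carbons C4 and C10 are near mirror images across the plane that holds C2 and C5: each bears an axial methyl and an equatorial carbon (C18, C9). Ring A of dehydroabietic acid, numbered in the opposite sense, supplies C4, C5 and C10 of this ent-labdane, provided O6 is set as the axial 6β-alcohol of the abietane. Precursor 19 is that cyclohexane with an E-enoate (C9=C11) on C10, the C7–C8 methyl ketone arm on C6, and O6 tied to C18 as a γ-lactone. SmI2 makes the C8 ketyl, which adds 6-exo to C9: one operation forms C8–C9, closes ring B and sets C8 and C9.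

Key step: step 15

Remarks on the chemistry
- **Assumption.** Commercial (+)-dehydroabietic acid has the natural configuration written for 1.
- **Numbering.** Target (labdane) numbers are used unless "abietane" is written.
  - Abietane C18, C4, C10 and C9 become C9, C10, C4 and C18.
  - C5 to C8 keep their numbers.
  - Abietane C19 and C20 become C20 and C19.
- **C6.**
  - In the abietane, C7 lies anti to abietane C4. In the new ring B it must lie anti to abietane C10.
  - This 120° turn about C5–C6 interchanges axial and equatorial on C6, so the equatorial 6-acetate of the target must be carried as the axial 6β-oxygen of the abietane.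
  - Any reagent that brings oxygen to the open α face of the Δ6 alkene would end as the 6-epimer. The alcohol is therefore made from the 6-ketone, with hydride coming from the α face.
- **Monocyclic stage.**
  - Once the old ring B is cut, ring A can flip, and the cis-1,3 functions on C9 and C18 could then react with each other.
  - The trans-fused 18,6-lactone is closed while O9 is still acetylated. It freezes the chair and keeps C8, C9 and C18 chemically distinct.
  - It also protects O6 and C18 through the key step. The carbon skeleton of 19 and 20 and the bond formed are unaffected by this choice.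
- **O8.** It is silylated before C12 receives a leaving group. A free O8 would close an ambroxide-type 8,12-ether.

Step 1
Reactants: 1 dehydroabietic acid
Product: 2 dehydroabietinol
Conditions: LiAlH4, THF, 0 °C to reflux
Reagents that add atoms: none
Why: LiAlH4 reduction of a carboxylic acid to the primary alcohol works even on this hindered tertiary acid and touches none of the three stereocentres.

Step 2
Reactants: 2 dehydroabietinol
Product: 3 abieta-8,11,13-trien-18-yl acetate
Conditions: Ac2O, pyridine, DMAP (cat.), CH2Cl2, rt
Reagents that add atoms: acetic anhydride, CC(=O)OC(C)=O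
Why: DMAP-catalysed acetylation masks the neopentyl alcohol (the future oxygen on C9) as an ester, the kind of protecting group that withstands CrO3 and RuO4.

Step 3
Reactants: 3 abieta-8,11,13-trien-18-yl acetate
Product: 4 7-oxoabieta-8,11,13-trien-18-yl acetate
Conditions: CrO3, AcOH, 40 °C
Reagents that add atoms: chromium trioxide, O=[Cr](=O)=O
Why: CrO3 benzylic oxidation converts the only benzylic CH2 (C7) into the aryl ketone, and stray oxidation at the isopropyl C–H would not matter because that part of ring C is excised in step 9.

Step 4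
Reactants: 4 7-oxoabieta-8,11,13-trien-18-yl acetate
Product: 5 7-hydroxyabieta-8,11,13-trien-18-yl acetate (C7 epimers)
Conditions: NaBH4, MeOH–THF, 0 °C
Reagents that add atoms: none
Why: NaBH4 reduction of the aryl ketone spares the acetate, and the configuration of the new C7 carbinol is irrelevant because C7 becomes sp2 in step 5.

Step 5
Reactants: 5 7-hydroxyabieta-8,11,13-trien-18-yl acetate
Product: 6 abieta-6,8,11,13-tetraen-18-yl acetate
Conditions: TsOH·H2O (cat.), toluene, reflux, Dean–Stark
Reagents that add atoms: none
Why: Acid-catalysed E1 dehydration through the benzylic C7 cation can lose a proton only from C6 and so gives the conjugated Δ6 alkene with C5 untouched.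

Step 6
Reactants: 6 abieta-6,8,11,13-tetraen-18-yl acetate
Product: 8 6-oxoabieta-8,11,13-trien-18-yl acetate, via 6α,7α-epoxide 7 (not isolated)
Conditions: DMDO, acetone–CH2Cl2, 0 °C; evaporate; BF3·OEt2 (0.2 equiv), CH2Cl2, −40 °C
Reagents that add atoms: dimethyldioxirane, CC1(C)OO1
Why: Epoxidation takes place on the α face because the two axial methyls cover the β face, and the Meinwald rearrangement then opens the epoxide at benzylic C7 and shifts hydride from C6 to C7, which places the carbonyl regiospecifically on C6.

Step 7
Reactants: 8 6-oxoabieta-8,11,13-trien-18-yl acetate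
Product: 9 6β-hydroxyabieta-8,11,13-trien-18-yl acetate
Conditions: NaBH4, CeCl3·7H2O, MeOH, −20 °C (8 used at once)
Reagents that add atoms: none
Why: In this Luche reduction hydride reaches C6 from the open α face, the β face being blocked by the two axial methyls in 1,3-relation to C6, so the axial 6β-alcohol is set, while CeCl3 suppresses enolisation toward C5 and C7.

Step 8
Reactants: 9 6β-hydroxyabieta-8,11,13-trien-18-yl acetate
Product: 10 6β-(2,2,2-trichloroethoxycarbonyloxy)abieta-8,11,13-trien-18-yl acetate
Conditions: TrocCl, pyridine, DMAP, CH2Cl2, 0 °C to reflux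
Reagents that add atoms: 2,2,2-trichloroethyl chloroformate, ClC(=O)OCC(Cl)(Cl)Cl
Why: DMAP-assisted acylation with the reactive chloroformate overcomes the hindrance of the axial alcohol, and the carbonate resists RuO4, deactivates the adjacent benzylic C7–H bonds by induction and can later be removed by zinc without touching the acetate.

Step 9
Reactants: 10 6β-(2,2,2-trichloroethoxycarbonyloxy)abieta-8,11,13-trien-18-yl acetate
Product: 11 seco diacid (C8 and C18 as CO2H, O6 as Troc carbonate, O9 as acetate)
Conditions: RuCl3·xH2O (5 mol %), NaIO4 (excess), EtOAc–MeCN–H2O, rt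
Reagents that add atoms: sodium periodate, [Na+].[O-]I(=O)(=O)=O (oxygen, relayed by RuO4, O=[Ru](=O)(=O)=O)
Why: RuO4 degradation of an alkylbenzene burns the ring down to the carboxylic acids of the ring carbons that bear alkyl groups, so abietane C8 stays as CO2H on C7 and abietane C9 as CO2H on the quaternary carbon, the old ring B is thereby cut, and the four stereocentres lie outside the reacting π system.

Step 10
Reactants: 11 seco diacid
Product: 13 acetoxy lactone acid (18,6-γ-lactone), via hydroxy diacid 12 (not isolated)
Conditions: Zn, AcOH, rt; filter; 60 °C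
Reagents that add atoms: none
Why: Zinc induces reductive fragmentation of the trichloroethyl carbonate, and the freed O6, which lies next to the equatorial C18 carboxyl, closes the trans-fused γ-lactone by acid-catalysed lactonisation with retention at C6, while O9 is still acetylated and cannot compete for C18.

Step 11
Reactants: 13 acetoxy lactone acid
Product: 14 hydroxy lactone acid (free C9 alcohol)
Conditions: K2CO3, MeOH, 0 °C to rt; work-up at pH 3
Reagents that add atoms: none
Why: Base-catalysed transesterification removes the primary acetate, whereas the lactone carbonyl is shielded by quaternary C4 and the trans ring fusion freezes the ring A chair so that the equatorial C9 alkoxide cannot reach C18.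

Step 12
Reactants: 14 hydroxy lactone acid
Product: 15 aldehyde lactone acid (C9 aldehyde)
Conditions: Dess–Martin periodinane, CH2Cl2, rt
Reagents that add atoms: none
Why: Dess–Martin oxidation stops at the aldehyde, tolerates the free acid and the lactone, and C10 has no hydrogen that could epimerise.

Step 13
Reactants: 15 aldehyde lactone acid; 16 trimethyl phosphonoacetate
Product: 17 enoate lactone acid (C9=C11 E-enoate, C8 still CO2H)
Conditions: 16, NaH, THF, 0 to 45 °C; acidic work-up
Reagents that add atoms: trimethyl phosphonoacetate 16, COC(=O)CP(=O)(OC)OC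
Why: The Horner–Wadsworth–Emmons reaction of a stabilised phosphonate with a non-enolisable neopentyl aldehyde is E-selective under thermodynamic control, and the C8 acid is merely carried as its carboxylate, which also blocks β-elimination of O6.

Step 14
Reactants: 17 enoate lactone acid
Product: 19 keto enoate lactone (seco-ring-B precursor), via acid chloride 18 (not isolated)
Conditions: (COCl)2, DMF (cat.), CH2Cl2, 0 °C to rt; evaporate; Me2Zn, Pd(PPh3)4 (5 mol %), THF–toluene, 0 °C; 19 filtered through neutral silica and used at once
Reagents that add atoms: oxalyl chloride, O=C(Cl)C(=O)Cl (the chlorine of 18); dimethylzinc, C[Zn]C (the C17 methyl of 19)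
Why: Acid chloride formation followed by palladium-catalysed Negishi acylation delivers one methyl group (C17) and stops at the ketone, and the non-basic organozinc leaves the enoate, the lactone and the elimination-prone β-acyloxy ketone intact.

Step 15
Reactants: 19 keto enoate lactone
Product: 20 methyl 8-hydroxy-13,14,15,16-tetranor-ent-labdan-12-oate 18,6-lactone
Conditions: SmI2 (2.5 equiv), t-BuOH (3 equiv), THF, −78 to −20 °C; cold pH 7 buffer quench
Reagents that add atoms: none
Why: SmI2 gives one electron to the C8 ketone, the samarium ketyl adds to C9 (the β-carbon of the E-enoate), and the C11 radical takes a second electron to become a trivalent samarium enolate that t-BuOH protonates. The closest known reaction type is the SmI2 ketyl–olefin reductive cyclisation of keto enoates to 2-hydroxycycloalkylacetates. Ring B closes 6-exo-trig through a chair that shares C5 and C10 with the rigid ring A chair. C9 is controlled by that chair: the C9=C11 arm stays pseudo-equatorial on the forming ring, so H9 ends axial and anti to the axial C20 methyl. C8 is controlled by the ketyl oxygen: the large solvated O–Sm group takes the equatorial site, anti to the ester arm with which it would otherwise suffer dipole repulsion, and this places C17 axial despite its 1,3-contact with C20. The step needs cyclisation to outrun ketyl protonation, enoate reduction and β-elimination of O6, and the substrate secures this because the trans-fused 18,6-lactone fixes H6 between the two axial methyls and C7 anti to C4, which holds C8 within bonding distance of C9, while the weak proton donor and the low temperature keep O8 from closing onto the C12 ester.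

Step 16
Reactants: 20 methyl 8-hydroxy-13,14,15,16-tetranor-ent-labdan-12-oate 18,6-lactone
Product: 21 8-O-triethylsilyl ether of 20
Conditions: TESOTf, 2,6-lutidine, CH2Cl2, −78 to 0 °C
Reagents that add atoms: triethylsilyl triflate, CC[Si](CC)(CC)OS(=O)(=O)C(F)(F)F
Why: A silyl triflate and a hindered pyridine base silylate even this tertiary alcohol, which is needed because a free O8 would displace any leaving group on C12 by 5-exo-tet closure to an ambroxide-type ether.

Step 17
Reactants: 21 8-O-triethylsilyl ether of 20
Product: 22 6,12,18-triol (8-OTES)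
Conditions: LiAlH4, THF, 0 °C to rt
Reagents that add atoms: none
Why: LiAlH4 reduces the methyl ester to the C12 alcohol and the lactone to the 6,18-diol in one operation without breaking any bond to a stereocentre, and the tertiary silyl ether survives.

Step 18
Reactants: 22 6,12,18-triol
Product: 23 12-iodo-6,18-diol (8-OTES)
Conditions: I2 (1.1 equiv), PPh3 (1.1 equiv), imidazole, CH2Cl2, −10 to 0 °C
Reagents that add atoms: iodine, II
Why: Garegg–Samuelsson iodination with one equivalent of reagent picks the unhindered primary C12 alcohol, since SN2 displacement is very slow at neopentyl C18 and at the secondary, flanked C6.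

Step 19
Reactants: 24 chloroprene
Product: 25 buta-1,3-dien-2-ylmagnesium chloride (THF solution)
Conditions: Mg, ZnCl2 (cat.), BrCH2CH2Br (initiator), THF, reflux
Reagents that add atoms: magnesium, [Mg]
Why: Magnesium insertion into the vinylic C–Cl bond of chloroprene, helped by catalytic ZnCl2, is the established way to the 2-butadienyl Grignard reagent.

Step 20
Reactants: 23 12-iodo-6,18-diol; 25 buta-1,3-dien-2-ylmagnesium chloride
Product: 26 ent-labda-13(16),14-diene-6,18-diol 8-OTES ether
Conditions: 25 (5 equiv), Li2CuCl4 (5 mol %), THF, −20 to 0 °C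
Reagents that add atoms: buta-1,3-dien-2-ylmagnesium chloride 25, C=CC(=C)[Mg]Cl
Why: Copper-catalysed cross-coupling of a primary alkyl iodide with the 2-butadienyl Grignard reagent (Kochi-type coupling) forms C12–C13 at the internal diene carbon, the two free hydroxyls only consume reagent as alkoxides, and the silylated O8 cannot cyclise onto C12.

Step 21
Reactants: 26 ent-labda-13(16),14-diene-6,18-diol 8-OTES ether
Product: 27 18-OTBS, 8-OTES, 6-ol
Conditions: TBSCl (1.1 equiv), imidazole, CH2Cl2, 0 °C
Reagents that add atoms: tert-butyldimethylsilyl chloride, CC(C)(C)[Si](C)(C)Cl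
Why: Silylation with TBSCl and imidazole is selective for the primary O18 over the secondary O6.

Step 22
Reactants: 27 18-OTBS, 8-OTES, 6-ol
Product: 28 6-acetate of 27
Conditions: Ac2O, pyridine, DMAP (cat.), CH2Cl2, rt
Reagents that add atoms: acetic anhydride, CC(=O)OC(C)=O
Why: DMAP-catalysed acetylation meets only one free hydroxyl, the equatorial O6.

Step 23
Reactants: 28 6-acetate of 27
Product: 29 target CNP0312185.1
Conditions: HF·pyridine, pyridine, THF, 0 °C to rt
Reagents that add atoms: none
Why: Buffered HF·pyridine cleaves both silyl ethers by fluoride-driven desilylation under conditions too mild to ionise the tertiary alcohol, to isomerise the diene or to move the acetyl group, which would need a seven-membered transition state to reach O18.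

Compound list
1 | dehydroabietic acid (abieta-8,11,13-trien-18-oic acid) | CC(C)c1ccc2c(c1)CC[C@@H]3[C@]2(C)CCC[C@@]3(C)C(=O)O | starting material
2 | dehydroabietinol (abieta-8,11,13-trien-18-ol) | CC(C)c1ccc2c(c1)CC[C@@H]3[C@]2(C)CCC[C@@]3(C)CO | intermediate
3 | abieta-8,11,13-trien-18-yl acetate | CC(C)c1ccc2c(c1)CC[C@@H]3[C@]2(C)CCC[C@@]3(C)COC(C)=O | intermediate
4 | 7-oxoabieta-8,11,13-trien-18-yl acetate | CC(C)c1ccc2c(c1)C(=O)C[C@@H]3[C@]2(C)CCC[C@@]3(C)COC(C)=O | intermediate
5 | 7-hydroxyabieta-8,11,13-trien-18-yl acetate, both C7 epimers (C7 left open because it is destroyed in step 5) | CC(C)c1ccc2c(c1)C(O)C[C@@H]3[C@]2(C)CCC[C@@]3(C)COC(C)=O | intermediate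
6 | abieta-6,8,11,13-tetraen-18-yl acetate | CC(C)c1ccc2c(c1)C=C[C@@H]3[C@]2(C)CCC[C@@]3(C)COC(C)=O | intermediate
7 | 6α,7α-epoxyabieta-8,11,13-trien-18-yl acetate | CC(C)c1ccc2c(c1)[C@@H]4O[C@@H]4[C@@H]3[C@]2(C)CCC[C@@]3(C)COC(C)=O | intermediate
8 | 6-oxoabieta-8,11,13-trien-18-yl acetate | CC(C)c1ccc2c(c1)CC(=O)[C@@H]3[C@]2(C)CCC[C@@]3(C)COC(C)=O | intermediate
9 | 6β-hydroxyabieta-8,11,13-trien-18-yl acetate (axial OH, syn to both axial methyls) | CC(C)c1ccc2c(c1)C[C@@H](O)[C@@H]3[C@]2(C)CCC[C@@]3(C)COC(C)=O | intermediate
10 | 6β-(2,2,2-trichloroethoxycarbonyloxy)abieta-8,11,13-trien-18-yl acetate | CC(C)c1ccc2c(c1)C[C@@H](OC(=O)OCC(Cl)(Cl)Cl)[C@@H]3[C@]2(C)CCC[C@@]3(C)COC(C)=O | intermediate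
11 | seco diacid: 3-(acetoxymethyl)-2-[2-carboxy-1-(2,2,2-trichloroethoxycarbonyloxy)ethyl]-1,3-dimethylcyclohexane-1-carboxylic acid; both methyls axial and cis, C18, C6 and C9 equatorial | CC(=O)OC[C@]1(C)CCC[C@](C)(C(=O)O)[C@H]1[C@H](OC(=O)OCC(Cl)(Cl)Cl)CC(=O)O | intermediate
12 | hydroxy diacid (11 without the carbonate) | CC(=O)OC[C@]1(C)CCC[C@](C)(C(=O)O)[C@H]1[C@H](O)CC(=O)O | intermediate
13 | acetoxy lactone acid: [4-(acetoxymethyl)-4,7a-dimethyl-1-oxooctahydroisobenzofuran-3-yl]acetic acid, trans-fused | CC(=O)OC[C@]1(C)CCC[C@]2(C)C(=O)O[C@H](CC(=O)O)[C@@H]12 | intermediate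
14 | hydroxy lactone acid: [4-(hydroxymethyl)-4,7a-dimethyl-1-oxooctahydroisobenzofuran-3-yl]acetic acid | OC[C@]1(C)CCC[C@]2(C)C(=O)O[C@H](CC(=O)O)[C@@H]12 | intermediate
15 | aldehyde lactone acid: (4-formyl-4,7a-dimethyl-1-oxooctahydroisobenzofuran-3-yl)acetic acid | O=C[C@]1(C)CCC[C@]2(C)C(=O)O[C@H](CC(=O)O)[C@@H]12 | intermediate
16 | trimethyl phosphonoacetate | COC(=O)CP(=O)(OC)OC | starting material
17 | enoate lactone acid: {4-[(E)-2-(methoxycarbonyl)vinyl]-4,7a-dimethyl-1-oxooctahydroisobenzofuran-3-yl}acetic acid | COC(=O)/C=C/[C@]1(C)CCC[C@]2(C)C(=O)O[C@H](CC(=O)O)[C@@H]12 | intermediate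
18 | acid chloride of 17 | COC(=O)/C=C/[C@]1(C)CCC[C@]2(C)C(=O)O[C@H](CC(=O)Cl)[C@@H]12 | intermediate
19 | keto enoate lactone, seco-ring-B precursor: methyl (E)-3-[4,7a-dimethyl-1-oxo-3-(2-oxopropyl)octahydroisobenzofuran-4-yl]acrylate (C8 methyl ketone, C9=C11 E-enoate, 18,6-lactone) | COC(=O)/C=C/[C@]1(C)CCC[C@]2(C)C(=O)O[C@H](CC(C)=O)[C@@H]12 | intermediate
20 | methyl 8-hydroxy-13,14,15,16-tetranor-ent-labdan-12-oate 18,6-lactone (8-OH and C11 equatorial, C17 axial) | COC(=O)C[C@H]1[C@]2(C)CCC[C@]3(C)C(=O)O[C@@H]([C@@H]23)C[C@]1(C)O | intermediate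
21 | 8-O-triethylsilyl ether of 20 | COC(=O)C[C@H]1[C@]2(C)CCC[C@]3(C)C(=O)O[C@@H]([C@@H]23)C[C@]1(C)O[Si](CC)(CC)CC | intermediate
22 | 8-(triethylsilyloxy)-13,14,15,16-tetranor-ent-labdane-6,12,18-triol | OCC[C@H]1[C@]2(C)CCC[C@](C)(CO)[C@H]2[C@H](O)C[C@]1(C)O[Si](CC)(CC)CC | intermediate
23 | 12-iodo-8-(triethylsilyloxy)-13,14,15,16-tetranor-ent-labdane-6,18-diol | ICC[C@H]1[C@]2(C)CCC[C@](C)(CO)[C@H]2[C@H](O)C[C@]1(C)O[Si](CC)(CC)CC | intermediate
24 | chloroprene (2-chlorobuta-1,3-diene) | C=CC(Cl)=C | starting material
25 | buta-1,3-dien-2-ylmagnesium chloride | C=CC(=C)[Mg]Cl | intermediate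
26 | 8-(triethylsilyloxy)-ent-labda-13(16),14-diene-6,18-diol | C=CC(=C)CC[C@H]1[C@]2(C)CCC[C@](C)(CO)[C@H]2[C@H](O)C[C@]1(C)O[Si](CC)(CC)CC | intermediate
27 | 18-(tert-butyldimethylsilyloxy)-8-(triethylsilyloxy)-ent-labda-13(16),14-dien-6-ol | C=CC(=C)CC[C@H]1[C@]2(C)CCC[C@](C)(CO[Si](C)(C)C(C)(C)C)[C@H]2[C@H](O)C[C@]1(C)O[Si](CC)(CC)CC | intermediate
28 | 6-acetate of 27 | C=CC(=C)CC[C@H]1[C@]2(C)CCC[C@](C)(CO[Si](C)(C)C(C)(C)C)[C@H]2[C@H](OC(C)=O)C[C@]1(C)O[Si](CC)(CC)CC | intermediate
29 | CNP0312185.1: 6-acetoxy-ent-labda-13(16),14-diene-8,18-diol (6-OAc, 8-OH and C18 equatorial) | C=CC(=C)CC[C@H]1[C@]2(C)CCC[C@](C)(CO)[C@H]2[C@H](OC(C)=O)C[C@]1(C)O | target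

Total step count: 23. Longest linear sequence: 22 (steps 1 to 18 and 20 to 23).

Steps most likely to fail

**First, step 15.**
- **What may go wrong:** the ketyl may add through the alternative chair that puts the O–Sm group axial and the methyl equatorial, so as to escape the 1,3-diaxial contact of C17 with C20. That is poor facial selectivity at C8.
- **Fallback (from 19, back at 20):** C8 is set after the C–C bond is made, not during it.
  - The cyclisation is run as in step 15, and the C8 epimer of 20 F1 is kept.
  - Burgess reagent (benzene, 50 °C) dehydrates it to the exocyclic 8(17)-alkene F2, together with the Δ7 alkene F3.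
  - Both alkenes give the same tertiary C8 radical in a Mukaiyama hydration (Mn(dpm)3 cat., PhSiH3, O2, i-PrOH, 0 °C, then PPh3).
  - Oxygen should be taken up on the face away from the axial C20 methyl. This gives the equatorial alcohol with the axial methyl, that is 20.

**Second, step 9.**
- **What may go wrong:** hydrogen abstraction from the benzylic C7–H bonds may run ahead of attack on the ring. The resulting conjugation deactivates the arene and, after cleavage, costs C8 by oxidative decarboxylation.
- **Fallback (from 10, back at 11):** a metal-oxo oxidant that can abstract hydrogen is replaced by one that only adds to π bonds.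
  - Exhaustive ozonolysis of 10 (O3, CH2Cl2–AcOH, −20 °C) cleaves the ring by cycloaddition.
  - Oxidative work-up with H2O2 in HCO2H breaks the α-dicarbonyl fragments down to the same two carboxyl groups.
  - The carbonate and the acetate are inert to both reagents. No new isolable compound is made (F0).

**Third, step 18.**
- **What may go wrong:** chemoselectivity among the three hydroxyls may be lost. In particular, the neopentyl O18 next to O6 may be activated and then cyclodehydrate to a 6,18-ether.
- **Fallback (from 21, back at 26):** the lactone is kept as the protecting group until the side chain is in place, at the cost of two extra steps.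
  - LiOH (THF–H2O, rt) saponifies only the unhindered ester and gives the C12 carboxylic acid F4. The shielded lactone recloses on acidification if it opens at all.
  - BH3·THF (0 °C) reduces the acid in the presence of the lactone to the C12 alcohol F5.
  - I2, PPh3 and imidazole then meet a single hydroxyl and give the C12 iodide F6.
  - Coupling with 25 and Li2CuCl4 at −20 °C gives the diene lactone F7.
  - LiAlH4 opens the lactone to 26.

Further compounds
F1 | step 15 | C8 epimer of 20 (8-OH axial, C17 equatorial) | COC(=O)C[C@H]1[C@]2(C)CCC[C@]3(C)C(=O)O[C@@H]([C@@H]23)C[C@@]1(C)O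
F2 | step 15 | methyl 13,14,15,16-tetranor-ent-labd-8(17)-en-12-oate 18,6-lactone | COC(=O)C[C@H]1[C@]2(C)CCC[C@]3(C)C(=O)O[C@@H]([C@@H]23)CC1=C
F3 | step 15 | methyl 13,14,15,16-tetranor-ent-labd-7-en-12-oate 18,6-lactone | COC(=O)C[C@H]1[C@]2(C)CCC[C@]3(C)C(=O)O[C@@H]([C@@H]23)C=C1C
F0 | step 9 | none | none
F4 | step 18 | 8-(triethylsilyloxy)-13,14,15,16-tetranor-ent-labdan-12-oic acid 18,6-lactone | OC(=O)C[C@H]1[C@]2(C)CCC[C@]3(C)C(=O)O[C@@H]([C@@H]23)C[C@]1(C)O[Si](CC)(CC)CC
F5 | step 18 | 12-hydroxy-8-(triethylsilyloxy)-13,14,15,16-tetranor-ent-labdan-18,6-olide | OCC[C@H]1[C@]2(C)CCC[C@]3(C)C(=O)O[C@@H]([C@@H]23)C[C@]1(C)O[Si](CC)(CC)CC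
F6 | step 18 | 12-iodo-8-(triethylsilyloxy)-13,14,15,16-tetranor-ent-labdan-18,6-olide | ICC[C@H]1[C@]2(C)CCC[C@]3(C)C(=O)O[C@@H]([C@@H]23)C[C@]1(C)O[Si](CC)(CC)CC
F7 | step 18 | 8-(triethylsilyloxy)-ent-labda-13(16),14-dien-18,6-olide | C=CC(=C)CC[C@H]1[C@]2(C)CCC[C@]3(C)C(=O)O[C@@H]([C@@H]23)C[C@]1(C)O[Si](CC)(CC)CC
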